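**Plan**

- Retrosynthesis: the ring B ketol bond C(=O)–CH2OH is cut first, leaving an aryl aldehyde and formaldehyde, and C9 is taken back from CH2OH to an ester.
- The C8–O bond to ring B and the C7–C8 bond are then cut together, giving a ring B phenol, O-acetylvanillin and ethyl diazoacetate.
- Enabling feature: C8 carries three different groups (the ring B phenol oxygen, the ring A carbinol carbon C7 and the one-carbon unit C9), so a diazoacetate carbene carbon can become C8 and take up the oxygen and C7 in one event.
- Forward order: syringaldehyde is masked as its dioxolane, the three components are joined at C8, the ester is reduced to C9H2OH with loss of the aryl acetate, the ring B aldehyde is freed and then hydroxymethylated. No ring is formed.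
- Stereochemistry: C7 and C8 are both set in the three-component coupling by a chiral zirconium–BINOL Lewis acid (anti, erythro) and are carried unchanged to the (7R,8S) target.

Key step: step 2

**Remarks on the chemistry**

- Numbering: C7 is the benzylic carbinol on ring A (the 4-hydroxy-3-methoxyphenyl ring), C8 the aryloxy-bearing carbon, C9 the CH2OH carbon. Ring B is the 2,6-dimethoxyphenoxy ring that carries the hydroxyacetyl group.
- The sense of induction of the zirconium–BINOL complex on this new type of ylide cannot be taken from precedent. Step 2 is written for the BINOL enantiomer that gives the drawn configuration. Assumption: in the fallback for step 2, where the sense likewise cannot be taken from precedent, (S)-3,3'-diiodo-BINOL is written, and the (R) ligand would be used should the (2S,3S) ester form.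
- Compound 3 (vanillin acetate) and compound 4 are bought.

**Route**

Step 1
Reactants: 1 syringaldehyde (4-hydroxy-3,5-dimethoxybenzaldehyde)
Product: 2 4-(1,3-dioxolan-2-yl)-2,6-dimethoxyphenol
Conditions: HOCH2CH2OH (5 equiv), p-TsOH·H2O (2 mol%), toluene, reflux, Dean–Stark; Et3N quench; chromatography on Et3N-deactivated silica
Reagents that add atoms: ethylene glycol, OCCO
Why: Acid-catalysed acetalisation with azeotropic removal of water should drive the aldehyde of 1 to the 1,3-dioxolane while the hindered phenol stays free, and neutralising the acid before work-up keeps the labile acetal from reverting; no stereocentre is formed.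

Step 2
Reactants: 2 4-(1,3-dioxolan-2-yl)-2,6-dimethoxyphenol; 3 4-formyl-2-methoxyphenyl acetate (O-acetylvanillin); 4 ethyl diazoacetate
Product: 6 ethyl (2R,3R)-3-(4-acetoxy-3-methoxyphenyl)-2-[4-(1,3-dioxolan-2-yl)-2,6-dimethoxyphenoxy]-3-hydroxypropanoate, via oxonium ylide 5 (not isolated)
Conditions: Zr(OBu)4 (15 mol%) and BINOL (30 mol%, whichever enantiomer delivers 6) premixed with 4 Å MS in CH2Cl2; then 2 (1.0 equiv), 3 (1.2 equiv), Rh2(OAc)4 (2 mol%), 0 °C; 4 (1.5 equiv) in CH2Cl2 added by syringe pump over 4 h
Reagents that add atoms: none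
Why: Proposed new method: Rh2(OAc)4 (divalent rhodium) decomposes 4 with loss of N2, the phenol oxygen of 2 adds to the electrophilic carbene carbon, and the resulting oxonium ylide 5 (a rhodium-associated ester enolate) should add through its carbanionic carbon to aldehyde 3 bound to the Zr(OBu)4–BINOL complex (tetravalent zirconium) before the 1,2-proton shift that would end in plain O–H insertion, so that C8–O and C7–C8 form in one operation; the closest known reaction type is the Rh2(OAc)4/chiral Lewis acid three-component coupling of aryldiazoacetates, alcohols and aldehydes by aldol trapping of oxonium ylides, and the unsubstituted diazoacetate with a phenol is the untested part. No ring closes. Both new stereocentres (C7 and C8, 2R,3R in 6) arise in the C–C bond-forming event under control of the chiral zirconium complex, which holds the aldehyde, shields one carbonyl face and, as in zirconium–BINOL Mukaiyama aldol additions, should favour the open anti (erythro) transition state. The step needs trapping to outrun proton transfer, anti over syn addition and one enantiomer. The acetoxy group makes the carbonyl of 3 more electrophilic than that of free vanillin and keeps its phenol from competing for the carbene, while the two methoxy groups flanking the oxygen of 2 crowd the oxonium centre and slow the proton shift. Slow addition of 4 keeps the diazo ester concentration low, which should hold back carbene dimerisation and direct zirconium-promoted addition of 4 to 3, and the acetal carbon of 2 is no acceptor under these conditions.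

Step 3
Reactants: 6 ethyl (2R,3R)-3-(4-acetoxy-3-methoxyphenyl)-2-[4-(1,3-dioxolan-2-yl)-2,6-dimethoxyphenoxy]-3-hydroxypropanoate
Product: 7 (1R,2S)-2-[4-(1,3-dioxolan-2-yl)-2,6-dimethoxyphenoxy]-1-(4-hydroxy-3-methoxyphenyl)propane-1,3-diol
Conditions: LiBH4 (4 equiv), THF, 0 °C to rt; quench with pH 7 phosphate buffer
Reagents that add atoms: none
Why: Ester reduction with LiBH4 should convert the α-aryloxy ester, activated by its α-oxygen and by lithium chelation to the C7 alkoxide, into the C9 primary alcohol and cleave the aryl acetate reductively in the same flask (the acetyl group leaving as ethanol), while the dioxolane and aryl ethers are inert to hydride and the cold, weakly basic medium allows neither enolisation at C8 nor retro-aldol cleavage.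

Step 4
Reactants: 7 (1R,2S)-2-[4-(1,3-dioxolan-2-yl)-2,6-dimethoxyphenoxy]-1-(4-hydroxy-3-methoxyphenyl)propane-1,3-diol
Product: 8 4-{[(1R,2S)-1,3-dihydroxy-1-(4-hydroxy-3-methoxyphenyl)propan-2-yl]oxy}-3,5-dimethoxybenzaldehyde
Conditions: 0.1 M HCl in THF–H2O (4:1), 0 °C to rt; NaHCO3 quench
Reagents that add atoms: water, O
Why: Acid-catalysed acetal hydrolysis should open the 2-aryl-1,3-dioxolane through its oxocarbenium ion in dilute acid at room temperature much faster than the C7 benzylic carbinol can ionise, so the ring B aldehyde is released with C7 and C8 intact.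

Step 5
Reactants: 8 4-{[(1R,2S)-1,3-dihydroxy-1-(4-hydroxy-3-methoxyphenyl)propan-2-yl]oxy}-3,5-dimethoxybenzaldehyde
Product: 9 1-(4-{[(1R,2S)-1,3-dihydroxy-1-(4-hydroxy-3-methoxyphenyl)propan-2-yl]oxy}-3,5-dimethoxyphenyl)-2-hydroxyethan-1-one (the target, 7R,8S)
Conditions: (CH2O)n (5 equiv), 3-ethylbenzothiazolium bromide (20 mol%), Et3N (20 mol%), EtOH, 60 °C, argon
Reagents that add atoms: paraformaldehyde (reacting as formaldehyde), C=O
Why: Carbene-catalysed cross-acyloin (benzoin-type) hydroxymethylation: the benzothiazol-2-ylidene generated from the salt and Et3N should turn the aldehyde carbon of 8 into a nucleophilic Breslow intermediate that adds to the excess of highly electrophilic formaldehyde faster than to a second molecule of 8, giving the hydroxyacetyl group, while the weak amine base at moderate temperature should leave the free phenol, the diol and the two remote stereocentres untouched.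

**Compound list**

1 | syringaldehyde (4-hydroxy-3,5-dimethoxybenzaldehyde) | COc1cc(C=O)cc(OC)c1O | starting material
2 | 4-(1,3-dioxolan-2-yl)-2,6-dimethoxyphenol | COc1cc(C2OCCO2)cc(OC)c1O | intermediate
3 | 4-formyl-2-methoxyphenyl acetate (O-acetylvanillin) | COc1cc(C=O)ccc1OC(C)=O | starting material
4 | ethyl diazoacetate | CCOC(=O)C=[N+]=[N-] | starting material
5 | oxonium ylide from 2 and the carbene of 4 (O-aryl O-H oxonium, carbanion α to the ester; not isolated) | CCOC(=O)[CH-][OH+]c1c(OC)cc(C2OCCO2)cc1OC | intermediate
6 | ethyl (2R,3R)-3-(4-acetoxy-3-methoxyphenyl)-2-[4-(1,3-dioxolan-2-yl)-2,6-dimethoxyphenoxy]-3-hydroxypropanoate | COc1cc([C@@H](O)[C@H](C(=O)OCC)Oc2c(OC)cc(C3OCCO3)cc2OC)ccc1OC(C)=O | intermediate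
7 | (1R,2S)-2-[4-(1,3-dioxolan-2-yl)-2,6-dimethoxyphenoxy]-1-(4-hydroxy-3-methoxyphenyl)propane-1,3-diol | COc1cc([C@@H](O)[C@H](CO)Oc2c(OC)cc(C3OCCO3)cc2OC)ccc1O | intermediate
8 | 4-{[(1R,2S)-1,3-dihydroxy-1-(4-hydroxy-3-methoxyphenyl)propan-2-yl]oxy}-3,5-dimethoxybenzaldehyde | COc1cc([C@@H](O)[C@H](CO)Oc2c(OC)cc(C=O)cc2OC)ccc1O | intermediate
9 | 1-(4-{[(1R,2S)-1,3-dihydroxy-1-(4-hydroxy-3-methoxyphenyl)propan-2-yl]oxy}-3,5-dimethoxyphenyl)-2-hydroxyethan-1-one | COc1cc([C@@H](O)[C@H](CO)Oc2c(OC)cc(C(=O)CO)cc2OC)ccc1O | target

**Totals**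

Total step count: 5. Longest linear sequence: 5 steps (1 → 2 → 6 → 7 → 8 → 9).

**Steps most likely to fail**

Step 2. The ylide may collapse by 1,2-proton shift to the simple O–H insertion product before it meets the aldehyde. The carbene may also dimerise, the diazo ester may add directly to the zirconium-bound aldehyde, or facial and anti/syn control may be poor. The fallback makes the same two bonds one after the other by known reactions and sets out from 2. Williamson etherification with ethyl bromoacetate (K2CO3, acetone, reflux) should give ethyl 2-[4-(1,3-dioxolan-2-yl)-2,6-dimethoxyphenoxy]acetate F1, which is also the compound the proton shift in step 2 would give, so that material could be recycled here. Enolisation with LiN(iPr)2 and trapping with Me3SiCl (THF, −78 °C) should give the ketene silyl acetal {[(Z)-2-[4-(1,3-dioxolan-2-yl)-2,6-dimethoxyphenoxy]-1-ethoxyethenyl]oxy}trimethylsilane F2; the Z geometry is expected from the chelated lithium enolate and is not critical. An anti-selective asymmetric Mukaiyama aldol addition of F2 to 3 (Zr(OtBu)4 (10 mol%), (S)-3,3'-diiodo-BINOL (12 mol%), PrOH (1 equiv) as silyl acceptor, toluene, 0 °C) should then deliver the anti ester, coming back to the route at 6.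

Step 5. The Breslow intermediate of this electron-rich aldehyde may form slowly, self-benzoin coupling may compete, and formaldehyde may condense with the free phenol ring under base. The fallback builds the ketol by stepwise known chemistry, from 8 to 9.
- Silylation of all three hydroxyls (tert-butyldimethylsilyl triflate, 2,6-lutidine, CH2Cl2, −78 to 0 °C) should give 4-{[(1R,2S)-1,3-bis(tert-butyldimethylsilyloxy)-1-[4-(tert-butyldimethylsilyloxy)-3-methoxyphenyl]propan-2-yl]oxy}-3,5-dimethoxybenzaldehyde F3.
- Grignard addition of MeMgBr (THF, −78 to 0 °C) should give the 1-arylethanol F4, as a mixture of epimers at the new carbinol.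
- Dess–Martin oxidation should give the aryl methyl ketone F5.
- LiN(SiMe3)2 and Me3SiCl (THF, −78 °C) should give the trimethylsilyl enol ether F6, used crude.
- Rubottom oxidation with mCPBA (NaHCO3, CH2Cl2, 0 °C) should give the 2-(trimethylsilyloxy) ketone F7.
- Global desilylation with HF·pyridine (THF–pyridine, 0 °C to rt) rejoins the route at 9.

Step 1. The para-hydroxyl makes the aldehyde a poor electrophile, so acetalisation may stall, and the acetal of the free phenol may revert on work-up or on silica. The fallback keeps the phenol masked while the acetal is made and sets out from 1. Acetylation (Ac2O, pyridine, rt) should give 4-formyl-2,6-dimethoxyphenyl acetate F8. Silyl-transfer acetalisation (1,2-bis(trimethylsilyloxy)ethane, Me3SiOTf (cat.), CH2Cl2, −78 °C) should give 4-(1,3-dioxolan-2-yl)-2,6-dimethoxyphenyl acetate F9. Methanolysis of the acetate under basic conditions that do not touch the acetal (K2CO3 (cat.), MeOH, rt) comes back to the route at 2.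

**Further compounds**

F1 | step 2 | ethyl 2-[4-(1,3-dioxolan-2-yl)-2,6-dimethoxyphenoxy]acetate | CCOC(=O)COc1c(OC)cc(C2OCCO2)cc1OC
F2 | step 2 | {[(Z)-2-[4-(1,3-dioxolan-2-yl)-2,6-dimethoxyphenoxy]-1-ethoxyethenyl]oxy}trimethylsilane | CCO/C(O[Si](C)(C)C)=C/Oc1c(OC)cc(C2OCCO2)cc1OC
F3 | step 5 | 4-{[(1R,2S)-1,3-bis(tert-butyldimethylsilyloxy)-1-[4-(tert-butyldimethylsilyloxy)-3-methoxyphenyl]propan-2-yl]oxy}-3,5-dimethoxybenzaldehyde | COc1cc([C@@H](O[Si](C)(C)C(C)(C)C)[C@H](CO[Si](C)(C)C(C)(C)C)Oc2c(OC)cc(C=O)cc2OC)ccc1O[Si](C)(C)C(C)(C)C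
F4 | step 5 | 1-(4-{[(1R,2S)-1,3-bis(tert-butyldimethylsilyloxy)-1-[4-(tert-butyldimethylsilyloxy)-3-methoxyphenyl]propan-2-yl]oxy}-3,5-dimethoxyphenyl)ethan-1-ol (epimers at the new carbinol) | COc1cc([C@@H](O[Si](C)(C)C(C)(C)C)[C@H](CO[Si](C)(C)C(C)(C)C)Oc2c(OC)cc(C(C)O)cc2OC)ccc1O[Si](C)(C)C(C)(C)C
F5 | step 5 | 1-(4-{[(1R,2S)-1,3-bis(tert-butyldimethylsilyloxy)-1-[4-(tert-butyldimethylsilyloxy)-3-methoxyphenyl]propan-2-yl]oxy}-3,5-dimethoxyphenyl)ethan-1-one | COc1cc([C@@H](O[Si](C)(C)C(C)(C)C)[C@H](CO[Si](C)(C)C(C)(C)C)Oc2c(OC)cc(C(C)=O)cc2OC)ccc1O[Si](C)(C)C(C)(C)C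
F6 | step 5 | trimethylsilyl enol ether of F5 (1-aryl-1-(trimethylsilyloxy)ethene) | COc1cc([C@@H](O[Si](C)(C)C(C)(C)C)[C@H](CO[Si](C)(C)C(C)(C)C)Oc2c(OC)cc(C(=C)O[Si](C)(C)C)cc2OC)ccc1O[Si](C)(C)C(C)(C)C
F7 | step 5 | 1-(4-{[(1R,2S)-1,3-bis(tert-butyldimethylsilyloxy)-1-[4-(tert-butyldimethylsilyloxy)-3-methoxyphenyl]propan-2-yl]oxy}-3,5-dimethoxyphenyl)-2-(trimethylsilyloxy)ethan-1-one | COc1cc([C@@H](O[Si](C)(C)C(C)(C)C)[C@H](CO[Si](C)(C)C(C)(C)C)Oc2c(OC)cc(C(=O)CO[Si](C)(C)C)cc2OC)ccc1O[Si](C)(C)C(C)(C)C
F8 | step 1 | 4-formyl-2,6-dimethoxyphenyl acetate | COc1cc(C=O)cc(OC)c1OC(C)=O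
F9 | step 1 | 4-(1,3-dioxolan-2-yl)-2,6-dimethoxyphenyl acetate | COc1cc(C2OCCO2)cc(OC)c1OC(C)=O
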